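**The balance.** Every G charged stays G, turns into E, or leaves some other way, so I watched the share of the charged G found as E.

| setting | violet | teal | ochre | blue | green |
|---|---|---|---|---|---|
| G | 0.100 M | 0.0600 M | 0.200 M | 0.100 M | 0.0330 M |
| X | 0.120 M | 0.0800 M | 0.120 M | 0.360 M | 0.120 M |
| J | 5.00 × 10⁻⁴ M | 5.00 × 10⁻⁴ M | 5.00 × 10⁻⁴ M | 5.00 × 10⁻⁴ M | 2.50 × 10⁻⁴ M |
| time |  |  |  |  | 35 h |

- violet run (time / h: [E] / M): 1.4: 0.0034; 2.7: 0.0069; 5.1: 0.0133; 9.7: 0.0222; 18: 0.0328; 35: 0.0402
- teal run (time / h: [E] / M): 1.4: 0.0021; 2.7: 0.0022; 5.1: 0.0054; 9.7: 0.0091; 18: 0.0133; 35: 0.0167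
- ochre run (time / h: [E] / M): 1.4: 0.0056; 2.7: 0.0107; 5.1: 0.0247; 9.7: 0.0460; 18: 0.0671; 35: 0.0806
- blue run (time / h: [E] / M): 1.4: 0.0095; 2.7: 0.0215; 5.1: 0.0429; 9.7: 0.0652; 18: 0.0724; 35: 0.0728

(scatter of a reading: 5 × 10⁻⁴ M)

- apparent order in [G] of the starting rate, round the charge of the violet run (the rate where two percent of its G have turned into E) (one fixed amount of E, the same in the runs compared)
- apparent order in [X] of the starting rate, round the charge of the violet run (the rate where two percent of its G have turned into E)
- E in the green run at 35 h, as a share of the G charged

- Overall: G + X -> E, with J as catalyst.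
- Constant volume, constant temperature.
- A reading of a species includes what of it is bound.
- An order is taken over about fifteen percent of the charge, up and down.

**The split.** At 35 h the violet run stood at 40.2%. The ochre run, with twice the G and the same [X], stood at 40.3%. A share that did not move with the charge of G suggested to me two paths for G, each first order in [G], racing each other. For the violet run that reading gives 0.672, and I called it the split, the E made per G gone another way, a selectivity factor. Scaled by the [X] of the blue run, it becomes 2.02, a share of 66.9%, and the blue reading was 72.8%. The rule was rough but pointed the right way.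

**The bracket.** The green run has the [X] of the violet run and half its J. I took the E path as proportional to J. Early violet readings give that path 0.0261 h⁻¹ per unit of G. With the split halved to 0.336, a finished green run gives 25.2%, my top. For the bottom I kept the violet loss, 0.0388 h⁻¹, added the halved E path, and asked how much of the green G was spent by 35 h. That lowers the share to 21.1%.

**The forecast.** It gave orders of 0.85 in [G] and 1 in [X], and 23% for the green run, with a range from 17% to 30%. That value sits inside my bracket, though on another ground, which read: “The catalyst is dying instead”.

**The result.** The orders came out at 0.74 and 0.98, and the green run gave 24.2%, inside the bracket.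

    J + G ⇌ JG (637.2 L mol⁻¹ h⁻¹, 107.6 h⁻¹)
    JG + X → E + J (112.7 L mol⁻¹ h⁻¹)
    G → Yx (0.05832 h⁻¹)
    G + X + E → 2 E (10.51 L² mol⁻² h⁻¹)

**One reason.** Read back, the green share gives a split of 0.319, against the 0.336 carried from the violet run. The other way out was G → Yx. The same green run without that step reached 59.4% instead of 24.2%, a difference of 35 percentage points.

(The numbers in the tables stem from a simulated flask for an exercise.)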